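**Retrosynthetic overview**
- Target 16 comes from silyl ether 15 by desilylation; 15 comes from 14 by one dissolving-metal operation that cleaves a temporary C4–N bond and the 2'-O-benzyl ether.
- 14 comes from 11 and 8 by a cationic [4+2] (oxa-Povarov-type) annulation that forms C2–C3 and C4–C4a and closes ring C, the only ring made in the route; rings A and B are bought.
- Enabling feature: O1–C2 is an aryl ether CH2 that can be ionized to the 2-oxadiene cation ArO+=CH2; C4a lies between O1-bearing C8a and C5–OMe and para to O7 (phloroglucinol-type nucleophile); C4 is a benzylic CH2, so a temporary nitrogen there can be removed reductively.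
- 8 comes from ring B aldehyde 5 (Takai iodo-olefination, copper N-vinylation with oxazolidinone 7); 5 comes from 1 by O-allylation, Claisen rearrangement to C3', cross-metathesis to prenyl and benzylation.
- 11 comes from 5-methoxyresorcinol 9 by monosilylation and O-acyloxymethylation.

Key step: step 9

Assumption: compounds 1, 7 and 9 are regarded as commercial, and the sense of induction in step 9 is taken from the s-trans ground-state model of (E)-N-alkenyl oxazolidinones.

Step 1
Reactants: 1 2-hydroxy-4-methoxybenzaldehyde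
Product: 2 4-methoxy-2-(prop-2-en-1-yloxy)benzaldehyde
Conditions: allyl bromide, K2CO3, DMF, 25 to 60 °C
Reagents that add atoms: allyl bromide C=CCBr
Why: Williamson O-allylation of the phenoxide, which should proceed cleanly although the 2-OH is chelated to the formyl group.

Step 2
Reactants: 2 4-methoxy-2-(prop-2-en-1-yloxy)benzaldehyde
Product: 3 2-hydroxy-4-methoxy-3-(prop-2-en-1-yl)benzaldehyde
Conditions: N,N-diethylaniline, 200 °C
Reagents that add atoms: none
Why: Aromatic Claisen rearrangement should deliver the allyl group to C3, the only free ortho position, since the other ortho carbon carries the formyl group.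

Step 3
Reactants: 3 2-hydroxy-4-methoxy-3-(prop-2-en-1-yl)benzaldehyde
Product: 4 2-hydroxy-4-methoxy-3-(3-methylbut-2-en-1-yl)benzaldehyde
Conditions: (H2IMes)(PCy3)Cl2Ru=CHPh (second-generation Grubbs catalyst, cat.), 2-methyl-2-butene (excess), CH2Cl2, 40 °C
Reagents that add atoms: 2-methyl-2-butene CC=C(C)C
Why: Olefin cross-metathesis of the terminal allyl group with excess 2-methyl-2-butene should give the prenyl group, whose trisubstituted alkene is inert to further metathesis.

Step 4
Reactants: 4 2-hydroxy-4-methoxy-3-(3-methylbut-2-en-1-yl)benzaldehyde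
Product: 5 2-(benzyloxy)-4-methoxy-3-(3-methylbut-2-en-1-yl)benzaldehyde
Conditions: benzyl bromide, K2CO3, DMF, 60 °C
Reagents that add atoms: benzyl bromide BrCc1ccccc1
Why: Williamson benzylation masks the 2-OH, so that neither the cation chemistry of step 9 nor the neighbouring prenyl group meets a free ortho phenol.

Step 5
Reactants: 5 2-(benzyloxy)-4-methoxy-3-(3-methylbut-2-en-1-yl)benzaldehyde
Product: 6 2-(benzyloxy)-1-[(E)-2-iodoethenyl]-4-methoxy-3-(3-methylbut-2-en-1-yl)benzene
Conditions: CrCl2 (divalent chromium, 6 equiv), CHI3, THF, 0 to 25 °C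
Reagents that add atoms: iodoform IC(I)I
Why: Takai olefination of an aryl aldehyde should give the (E)-vinyl iodide, and the prenyl group and benzyl ether are inert to the chromium carbenoid.

Step 6
Reactants: 6 2-(benzyloxy)-1-[(E)-2-iodoethenyl]-4-methoxy-3-(3-methylbut-2-en-1-yl)benzene; 7 (S)-4-isopropyloxazolidin-2-one
Product: 8 (S)-3-{(E)-2-[2-(benzyloxy)-4-methoxy-3-(3-methylbut-2-en-1-yl)phenyl]ethenyl}-4-isopropyloxazolidin-2-one
Conditions: CuI (cat.), N,N'-dimethylethylenediamine (cat.), K2CO3, toluene, 110 °C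
Reagents that add atoms: none
Why: Copper-catalysed Goldberg-type N-vinylation of the carbamate N–H with a vinyl iodide should proceed with retention of the (E)-geometry.

Step 7
Reactants: 9 5-methoxybenzene-1,3-diol (5-methoxyresorcinol)
Product: 10 3-methoxy-5-[(triisopropylsilyl)oxy]phenol
Conditions: chlorotriisopropylsilane (1.0 equiv), imidazole, DMF, 0 to 25 °C
Reagents that add atoms: chlorotriisopropylsilane CC(C)[Si](Cl)(C(C)C)C(C)C
Why: Statistical monosilylation of a symmetric diphenol, with diol and bis-silyl ether separable and recyclable; the bulky silyl group is chosen because it must later shield C8.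

Step 8
Reactants: 10 3-methoxy-5-[(triisopropylsilyl)oxy]phenol
Product: 11 {3-methoxy-5-[(triisopropylsilyl)oxy]phenoxy}methyl 2,2-dimethylpropanoate
Conditions: NaH, DMF, 0 °C; then chloromethyl pivalate, NaI (cat.), 0 to 25 °C
Reagents that add atoms: chloromethyl pivalate CC(C)(C)C(=O)OCCl
Why: O-alkylation of the sodium phenoxide with an acyloxymethyl halide gives an O,O-acetal whose hindered pivalate resists acyl transfer and can later be ionized by a silyl triflate.

Step 9
Reactants: 8 (S)-3-{(E)-2-[2-(benzyloxy)-4-methoxy-3-(3-methylbut-2-en-1-yl)phenyl]ethenyl}-4-isopropyloxazolidin-2-one; 11 {3-methoxy-5-[(triisopropylsilyl)oxy]phenoxy}methyl 2,2-dimethylpropanoate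
Product: 14 (S)-3-{(3S,4S)-3-[2-(benzyloxy)-4-methoxy-3-(3-methylbut-2-en-1-yl)phenyl]-5-methoxy-7-[(triisopropylsilyl)oxy]chroman-4-yl}-4-isopropyloxazolidin-2-one (3,4-trans), via aryloxymethyl cation 12 (not isolated), via N-acyliminium ion 13 (not isolated)
Conditions: TMSOTf (Me3SiOSO2CF3, 1.2 equiv), 2,6-di-tert-butyl-4-methylpyridine (1.5 equiv), CH2Cl2, −78 to −40 °C; then Et3N, aq. NaHCO3
Reagents that add atoms: none
Why: Proposed new method: TMSOTf should ionize the acyloxymethyl acetal 11 at the pivalate to the aryloxymethyl cation 12, a cationic 2-oxadiene whose CH2 is attacked by the aryl-bearing β-carbon of enamide 8 (C2–C3), and the resulting N-acyliminium ion 13 is trapped by the ring A carbon between the ether oxygen and the methoxy group (C4–C4a), the proton going to the hindered pyridine. The closest known reaction types are the oxa-Povarov annulation of aryl oxocarbenium ions with alkenes, the Povarov reaction of enamides, and inverse-electron-demand hetero-Diels–Alder reactions of chiral N-alkenyl oxazolidinones. Ring C closes as a formal [4+2] cycloaddition, in the stepwise picture by a 6-(enolendo)-exo-trig Friedel–Crafts attack on the C=N+ bond. C3 is set by the auxiliary: in the s-trans conformer (C=C anti to the carbamate C=O) the isopropyl group at C4 of the oxazolidinone covers one face of the β-carbon, so the cation adds to the other face and gives the C3 arrangement that is 3R once nitrogen is gone from C4 (it is named 3S in 14 only because the nitrogen raises the priority of C4); C4 forms trans to the aryl group by suprafacial addition to the (E)-alkene and is erased in step 10. The step needs attack at the β- and not the α-carbon of the alkene, secured by the N-acyl enamine polarization; closure at C4a and not C8, for which the triisopropylsilyl ether shields C8 while its oxygen still activates C4a from the para position; and survival of the prenyl group and benzyl ether, secured by the far higher π-nucleophilicity of the enamide and by the proton scavenger.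

Step 10
Reactants: 14 (S)-3-{(3S,4S)-3-[2-(benzyloxy)-4-methoxy-3-(3-methylbut-2-en-1-yl)phenyl]-5-methoxy-7-[(triisopropylsilyl)oxy]chroman-4-yl}-4-isopropyloxazolidin-2-one
Product: 15 (3R)-3-[2-hydroxy-4-methoxy-3-(3-methylbut-2-en-1-yl)phenyl]-5-methoxy-7-[(triisopropylsilyl)oxy]chroman
Conditions: Li (excess), NH3(l)/THF, −78 °C; then solid NH4Cl
Reagents that add atoms: none
Why: Dissolving-metal (Birch-type) reduction should cleave both the benzylic C4–N bond of the N-benzylic carbamate and the O-benzyl ether by electron transfer, the C4 carbanion being protonated by ammonia; C3 is not touched, the isolated prenyl alkene is not reduced without an added alcohol, and the isopropyl oxazolidinone has no benzylic bond of its own and is released intact.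

Step 11
Reactants: 15 (3R)-3-[2-hydroxy-4-methoxy-3-(3-methylbut-2-en-1-yl)phenyl]-5-methoxy-7-[(triisopropylsilyl)oxy]chroman
Product: 16 (3R)-3-[2-hydroxy-4-methoxy-3-(3-methylbut-2-en-1-yl)phenyl]-5-methoxychroman-7-ol (CNP0119532.1)
Conditions: TBAF (Bu4NF), THF, 0 °C; then aq. NH4Cl
Reagents that add atoms: none
Why: Fluoride-induced Si–O cleavage of the aryl silyl ether under non-acidic conditions leaves the ortho-prenyl phenol and the stereocentre unchanged.

**Compound list**
1 | 2-hydroxy-4-methoxybenzaldehyde | COc1ccc(C=O)c(O)c1 | starting material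
2 | 4-methoxy-2-(prop-2-en-1-yloxy)benzaldehyde | COc1ccc(C=O)c(OCC=C)c1 | intermediate
3 | 2-hydroxy-4-methoxy-3-(prop-2-en-1-yl)benzaldehyde | COc1ccc(C=O)c(O)c1CC=C | intermediate
4 | 2-hydroxy-4-methoxy-3-(3-methylbut-2-en-1-yl)benzaldehyde | COc1ccc(C=O)c(O)c1CC=C(C)C | intermediate
5 | 2-(benzyloxy)-4-methoxy-3-(3-methylbut-2-en-1-yl)benzaldehyde | COc1ccc(C=O)c(OCc2ccccc2)c1CC=C(C)C | intermediate
6 | 2-(benzyloxy)-1-[(E)-2-iodoethenyl]-4-methoxy-3-(3-methylbut-2-en-1-yl)benzene | COc1ccc(/C=C/I)c(OCc2ccccc2)c1CC=C(C)C | intermediate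
7 | (S)-4-isopropyloxazolidin-2-one | CC(C)[C@H]1COC(=O)N1 | starting material
8 | (S)-3-{(E)-2-[2-(benzyloxy)-4-methoxy-3-(3-methylbut-2-en-1-yl)phenyl]ethenyl}-4-isopropyloxazolidin-2-one | COc1ccc(/C=C/N2C(=O)OC[C@@H]2C(C)C)c(OCc2ccccc2)c1CC=C(C)C | intermediate
9 | 5-methoxybenzene-1,3-diol (5-methoxyresorcinol) | COc1cc(O)cc(O)c1 | starting material
10 | 3-methoxy-5-[(triisopropylsilyl)oxy]phenol | COc1cc(O)cc(O[Si](C(C)C)(C(C)C)C(C)C)c1 | intermediate
11 | {3-methoxy-5-[(triisopropylsilyl)oxy]phenoxy}methyl 2,2-dimethylpropanoate | COc1cc(OCOC(=O)C(C)(C)C)cc(O[Si](C(C)C)(C(C)C)C(C)C)c1 | intermediate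
12 | {3-methoxy-5-[(triisopropylsilyl)oxy]phenyl}(methylidene)oxonium triflate (aryloxymethyl cation) | C=[O+]c1cc(OC)cc(O[Si](C(C)C)(C(C)C)C(C)C)c1.[O-]S(=O)(=O)C(F)(F)F | intermediate
13 | N-acyliminium triflate formed by C2–C3 bond formation (open chain, C3 set, ring C not yet closed) | COc1cc(OC[C@H](C=[N+]2C(=O)OC[C@@H]2C(C)C)c2ccc(OC)c(CC=C(C)C)c2OCc2ccccc2)cc(O[Si](C(C)C)(C(C)C)C(C)C)c1.[O-]S(=O)(=O)C(F)(F)F | intermediate
14 | (S)-3-{(3S,4S)-3-[2-(benzyloxy)-4-methoxy-3-(3-methylbut-2-en-1-yl)phenyl]-5-methoxy-7-[(triisopropylsilyl)oxy]chroman-4-yl}-4-isopropyloxazolidin-2-one | COc1cc(O[Si](C(C)C)(C(C)C)C(C)C)cc2c1[C@@H](N1C(=O)OC[C@@H]1C(C)C)[C@H](c1ccc(OC)c(CC=C(C)C)c1OCc1ccccc1)CO2 | intermediate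
15 | (3R)-3-[2-hydroxy-4-methoxy-3-(3-methylbut-2-en-1-yl)phenyl]-5-methoxy-7-[(triisopropylsilyl)oxy]chroman | COc1cc(O[Si](C(C)C)(C(C)C)C(C)C)cc2c1C[C@H](c1ccc(OC)c(CC=C(C)C)c1O)CO2 | intermediate
16 | (3R)-3-[2-hydroxy-4-methoxy-3-(3-methylbut-2-en-1-yl)phenyl]-5-methoxychroman-7-ol | COc1cc(O)cc2c1C[C@H](c1ccc(OC)c(CC=C(C)C)c1O)CO2 | target

**Step count**
Total steps: 11. Longest linear sequence: 9 (steps 1 to 6, then 9, 10 and 11).

**Steps most likely to fail**

Step 9 (proposed new method). What may go wrong:
- erosion of facial selectivity at the β-carbon of the enamide;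
- ring closure at C8 instead of C4a;
- oligomerization of the aryloxymethyl cation on the electron-rich ring A;
- acid-induced loss of the oxazolidinone from C4 followed by elimination.

A minor C3 epimer of 14 would be a diastereomer and could be removed by chromatography before the auxiliary is cleaved. The fallback uses known chemistry and makes the other two bonds of ring C (O1–C2 and C3–C4) by an inverse-electron-demand hetero-Diels–Alder reaction of an ortho-quinone methide, in which C4 is already attached to C4a, so the ring A regiochemistry is fixed. It sets out from 6 and returns to the route at 15. Vinyl iodide 6 would be coupled (CuI, N,N'-dimethylethylenediamine, K2CO3, toluene, 110 °C) with commercial (R)-4-isopropyloxazolidin-2-one to give (R)-3-{(E)-2-[2-(benzyloxy)-4-methoxy-3-(3-methylbut-2-en-1-yl)phenyl]ethenyl}-4-isopropyloxazolidin-2-one F1; the enantiomeric auxiliary is needed because the β-carbon now bonds to C4 and not to C2. Commercial 2,4-dihydroxy-6-methoxybenzaldehyde would be silylated at its non-chelated 4-OH (chlorotriisopropylsilane, imidazole, DMF) to 2-hydroxy-6-methoxy-4-[(triisopropylsilyl)oxy]benzaldehyde F2 and reduced (NaBH4, MeOH, 0 °C) to 2-(hydroxymethyl)-3-methoxy-5-[(triisopropylsilyl)oxy]phenol F3, to be used at once. Heating F3 with F1 in toluene at 110 °C should expel water to the ortho-quinone methide 3-methoxy-6-methylidene-5-[(triisopropylsilyl)oxy]cyclohexa-2,4-dien-1-one F4, which the enamide traps in an auxiliary-controlled endo [4+2] cycloaddition to (R)-3-{(2S,3R)-3-[2-(benzyloxy)-4-methoxy-3-(3-methylbut-2-en-1-yl)phenyl]-5-methoxy-7-[(triisopropylsilyl)oxy]chroman-2-yl}-4-isopropyloxazolidin-2-one F5. Ionic reduction of the N,O-acetal (BF3·OEt2, Et3SiH, CH2Cl2, −78 °C) should give (3R)-3-[2-(benzyloxy)-4-methoxy-3-(3-methylbut-2-en-1-yl)phenyl]-5-methoxy-7-[(triisopropylsilyl)oxy]chroman F6, and debenzylation with lithium naphthalenide (LiC10H8, THF, −25 °C) returns 15.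

Step 10. What may go wrong: incomplete electron transfer into the electron-rich ring A, so that the benzyl ether is cleaved but the C4–N bond stays, or over-reduction of the arene rings. The fallback replaces the carbanion pathway by cation exchange and radical reduction; it sets out from 14 and returns at 15. Treatment of 14 with thiophenol and BF3·OEt2 (CH2Cl2, −78 °C) should exchange the oxazolidinone, through the trioxygenated benzylic cation, for a phenylthio group, giving (3R)-3-[2-(benzyloxy)-4-methoxy-3-(3-methylbut-2-en-1-yl)phenyl]-5-methoxy-4-(phenylsulfanyl)-7-[(triisopropylsilyl)oxy]chroman F7 as a mixture of C4 epimers. Radical desulfurization (Bu3SnH, AIBN, toluene, 90 °C) should then give the benzyl ether F6 described above, and lithium naphthalenide debenzylation returns 15.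

Step 6. What may go wrong: slow N-vinylation of the hindered carbamate nitrogen, with competing base-induced elimination of HI or loss of alkene geometry. The fallback builds the enamide by hydroamidation and avoids the vinyl iodide; it sets out from 5 and returns at 8. Aldehyde 5 would be homologated with dimethyl (1-diazo-2-oxopropyl)phosphonate (K2CO3, MeOH, 25 °C) to 2-(benzyloxy)-1-ethynyl-4-methoxy-3-(3-methylbut-2-en-1-yl)benzene F8. Ruthenium-catalysed anti-Markovnikov addition of 7 to the alkyne ((cod)Ru(C4H7)2, P(n-Bu)3, 4-dimethylaminopyridine, toluene, 100 °C) should then give the (E)-enamide 8.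

**Further compounds**
F1 | step 9 | (R)-3-{(E)-2-[2-(benzyloxy)-4-methoxy-3-(3-methylbut-2-en-1-yl)phenyl]ethenyl}-4-isopropyloxazolidin-2-one | COc1ccc(/C=C/N2C(=O)OC[C@H]2C(C)C)c(OCc2ccccc2)c1CC=C(C)C
F2 | step 9 | 2-hydroxy-6-methoxy-4-[(triisopropylsilyl)oxy]benzaldehyde | COc1cc(O[Si](C(C)C)(C(C)C)C(C)C)cc(O)c1C=O
F3 | step 9 | 2-(hydroxymethyl)-3-methoxy-5-[(triisopropylsilyl)oxy]phenol | COc1cc(O[Si](C(C)C)(C(C)C)C(C)C)cc(O)c1CO
F4 | step 9 | 3-methoxy-6-methylidene-5-[(triisopropylsilyl)oxy]cyclohexa-2,4-dien-1-one | COC1=CC(O[Si](C(C)C)(C(C)C)C(C)C)=CC(=O)C1=C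
F5 | step 9 | (R)-3-{(2S,3R)-3-[2-(benzyloxy)-4-methoxy-3-(3-methylbut-2-en-1-yl)phenyl]-5-methoxy-7-[(triisopropylsilyl)oxy]chroman-2-yl}-4-isopropyloxazolidin-2-one | COc1cc(O[Si](C(C)C)(C(C)C)C(C)C)cc2c1C[C@H](c1ccc(OC)c(CC=C(C)C)c1OCc1ccccc1)[C@@H](N1C(=O)OC[C@H]1C(C)C)O2
F6 | step 9 | (3R)-3-[2-(benzyloxy)-4-methoxy-3-(3-methylbut-2-en-1-yl)phenyl]-5-methoxy-7-[(triisopropylsilyl)oxy]chroman | COc1cc(O[Si](C(C)C)(C(C)C)C(C)C)cc2c1C[C@H](c1ccc(OC)c(CC=C(C)C)c1OCc1ccccc1)CO2
F7 | step 10 | (3R)-3-[2-(benzyloxy)-4-methoxy-3-(3-methylbut-2-en-1-yl)phenyl]-5-methoxy-4-(phenylsulfanyl)-7-[(triisopropylsilyl)oxy]chroman (C4 epimers) | COc1cc(O[Si](C(C)C)(C(C)C)C(C)C)cc2c1C(Sc1ccccc1)[C@H](c1ccc(OC)c(CC=C(C)C)c1OCc1ccccc1)CO2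
F8 | step 6 | 2-(benzyloxy)-1-ethynyl-4-methoxy-3-(3-methylbut-2-en-1-yl)benzene | COc1ccc(C#C)c(OCc2ccccc2)c1CC=C(C)C
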